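Retrosynthesis: the C3=C4 alkene goes back to the chroman. The C7 phenol goes back to an isopropyl ether and the ring A ortho phenol to a methyl ether. Ring B is then cut at C4a–C5 and C8–C8a.
Enabling feature: in ring B the aroyl-bearing C5 is meta to both oxygenated carbons, C7 and C8a. C5–C6–C7–C8 therefore map onto C6–C5–C4–C3 of a 6-aroyl-4-alkoxy-2-pyrone. C4a–C8a map onto the C=C of a ketene acetal made from the lactone that already holds O1, C2 with its two methyl groups, C3 and C4.
Further cuts: the ring A–carbonyl bond goes back to lithiated 1,3,5-trimethoxybenzene and a pyrone-6-carbaldehyde made from triacetic acid lactone. The lactone comes from glutaric anhydride and MeMgBr.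
Forward order: ring A is bought and the pyran ring is made as the lactone. Ring B is closed last by (4+2) cycloaddition with loss of CO2 and silanol. BCl3 then frees both phenols and DDQ installs C3=C4.
Stereochemistry: the target has no stereocentre. The centres of the carbinol and of the cycloadducts are transient and disappear on oxidation and aromatisation.

Key step: step 7

Remark on the chemistry: the ketene acetal carries OSiMe2t-Bu rather than O-alkyl as the group lost on aromatisation. O-alkylating a lactone that has a tertiary alkyl–oxygen bond would give a lactonium salt prone to fragmentation, whereas enolate silylation runs under basic conditions.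

Step 1
Reactants: 1 4-hydroxy-6-methyl-2H-pyran-2-one
Product: 2 4-isopropoxy-6-methyl-2H-pyran-2-one
Conditions: i-PrOH, PPh3, DIAD, THF, 0 °C to rt
Reagents that add atoms: propan-2-ol, CC(C)O
Why: Mitsunobu etherification, in which the acidic vinylogous carboxylic OH of 1 is a competent pronucleophile and reacts on the C4 oxygen, avoiding the C3-alkylated and 2-alkoxy-4-pyrone isomers that can accompany base-mediated alkylation with a secondary halide.

Step 2
Reactants: 2 4-isopropoxy-6-methyl-2H-pyran-2-one
Product: 3 4-isopropoxy-2-oxo-2H-pyran-6-carbaldehyde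
Conditions: SeO2, 1,4-dioxane, 160 °C, sealed tube
Reagents that add atoms: selenium dioxide, O=[Se]=O
Why: Riley oxidation of the only allylic C–H position, the C6 methyl group on C5=C6, a transformation established for the 4-methoxy analogue, while the isopropyl ether offers no allylic hydrogen.

Step 3
Reactants: 4 1,3,5-trimethoxybenzene; 3 4-isopropoxy-2-oxo-2H-pyran-6-carbaldehyde
Product: 6 6-[hydroxy(2,4,6-trimethoxyphenyl)methyl]-4-isopropoxy-2H-pyran-2-one (racemic), via 2,4,6-trimethoxyphenyllithium 5 (not isolated)
Conditions: n-BuLi, THF, 0 °C to rt; solution of 5 (1 equiv) added to 3, THF, –78 °C; aq NH4Cl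
Reagents that add atoms: none
Why: Directed ortho-lithiation between two methoxy groups followed by 1,2-addition of the bulky aryllithium to the aldehyde, which at –78 °C with inverse addition should outrun attack on the donor-stabilised lactone carbonyl, the new carbinol centre being racemic and erased in step 4.

Step 4
Reactants: 6 6-[hydroxy(2,4,6-trimethoxyphenyl)methyl]-4-isopropoxy-2H-pyran-2-one
Product: 7 4-isopropoxy-6-(2,4,6-trimethoxybenzoyl)-2H-pyran-2-one
Conditions: Dess–Martin periodinane, CH2Cl2, rt
Reagents that add atoms: none
Why: Dess–Martin oxidation runs under near-neutral, non-ionising conditions, which suits a carbinol next to a very electron-rich aryl ring that could ionise in acid.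

Step 5
Reactants: 8 glutaric anhydride
Product: 10 6,6-dimethyltetrahydro-2H-pyran-2-one, via 5-hydroxy-5-methylhexanoic acid 9 (not isolated)
Conditions: MeMgBr (2.2 equiv), THF, –20 °C to rt; then 2 M HCl, rt
Reagents that add atoms: methylmagnesium bromide, C[Mg]Br
Why: Double Grignard addition, in which the first equivalent opens the anhydride to a keto carboxylate whose carboxylate is inert, the second adds to the ketone, and the tertiary delta-hydroxy acid lactonises on acidification with help from the gem-dimethyl effect.

Step 6
Reactants: 10 6,6-dimethyltetrahydro-2H-pyran-2-one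
Product: 12 6-(tert-butyldimethylsilyloxy)-2,2-dimethyl-3,4-dihydro-2H-pyran, via lithium enolate 11 (not isolated)
Conditions: LDA, THF, –78 °C; TBSCl, DMPU, –78 °C to rt; pentane, filtration, bulb-to-bulb distillation
Reagents that add atoms: tert-butyldimethylsilyl chloride, CC(C)(C)[Si](C)(C)Cl
Why: Kinetic enolisation and O-silylation to a cyclic silyl ketene acetal is standard for delta-lactones, TBSCl in the presence of DMPU goes to oxygen, and the basic medium leaves the tertiary C–O bond untouched.

Step 7
Reactants: 7 4-isopropoxy-6-(2,4,6-trimethoxybenzoyl)-2H-pyran-2-one; 12 6-(tert-butyldimethylsilyloxy)-2,2-dimethyl-3,4-dihydro-2H-pyran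
Product: 15 (7-isopropoxy-2,2-dimethylchroman-5-yl)(2,4,6-trimethoxyphenyl)methanone, via bridged lactone adduct 13 (not isolated), via 8a-silyloxy-4a,8a-dihydrochroman 14 (not isolated)
Conditions: 12 (3 equiv), toluene (1 M), 130 °C, sealed tube, Ar; then TsOH·H2O (cat.), 60 °C
Reagents that add atoms: none
Why: In an inverse-electron-demand Diels–Alder reaction the nucleophilic CH carbon of 12 (future C4a) bonds to pyrone C6 (future C5) and the dioxygenated carbon (future C8a) bonds to pyrone C3 (future C8), asynchronously or through a short-lived zwitterion, to give 13; retro-(4+2) loss of CO2 gives 14, and elimination of t-BuMe2SiOH across C4a–C8a, completed by the acid finish, aromatises it irreversibly. The closest known reaction type is the cycloaddition of acceptor-substituted 2-pyrones (carboalkoxy, sulfonyl, halo) with ketene acetals and silyl enol ethers, which gives oxygenated arenes after loss of CO2 and of the alcohol or silanol. Ring B is the only ring closed, by intermolecular (4+2) annulation onto the C=C of the preformed dihydropyran, so the pyran ends up fused at C4a–C8a. The four stereocentres of 13 (cis fusion from suprafacial addition, endo or exo open) all vanish on aromatisation, so no stereocontrol is needed. The step needs orientation and periselectivity: C6 is the delta terminus of the lactone dienoate and is not reached by the C4 isopropoxy donor, which instead enriches C3 and so pairs it with the oxocarbenium carbon, and the reverse orientation would have to join the two fully substituted carbons; the aroyl group alone would polarise toward C5 and C3, but O1 and the C4 oxygen blunt those positions, so its main effect is to lower the diene LUMO, which it can do because the di-ortho-substituted aryl ring is twisted out of conjugation with the carbonyl. The bulky TBS group slows silyl transfer in a stepwise path, and if 14 aromatised by expelling O1 instead of the silanol, the acid finish should re-close the tertiary carbinol onto that oxygen to give the same chroman.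

Step 8
Reactants: 15 (7-isopropoxy-2,2-dimethylchroman-5-yl)(2,4,6-trimethoxyphenyl)methanone
Product: 17 (7-hydroxy-2,2-dimethylchroman-5-yl)(2-hydroxy-4,6-dimethoxyphenyl)methanone, via bis(dichloroboryl) aryloxide 16 (not isolated)
Conditions: BCl3 (3 equiv), CH2Cl2, –78 to 0 °C; then H2O
Reagents that add atoms: none
Why: Lewis-acid ether cleavage, in which BCl3 chelated between the ketone and an ortho methoxy group removes only one of the two equivalent ortho methyl groups, dealkylates the secondary isopropyl aryl ether but not the unassisted para methyl ether, and meets the saturated chroman rather than the acid-sensitive chromene, any opening of C2–O1 being repaired by acid-catalysed re-closure to the thermodynamically preferred 2,2-dimethylchroman.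

Step 9
Reactants: 17 (7-hydroxy-2,2-dimethylchroman-5-yl)(2-hydroxy-4,6-dimethoxyphenyl)methanone
Product: 19 (2-hydroxy-4,6-dimethoxyphenyl)(7-hydroxy-2,2-dimethyl-2H-chromen-5-yl)methanone, via para-quinone methide 18 (not isolated)
Conditions: DDQ (1.2 equiv), 1,4-dioxane, 80 °C
Reagents that add atoms: none
Why: DDQ dehydrogenation of a 2,2-dimethylchroman, in which hydride leaves C4 with help from the free para C7–OH and the ortho O1, the quinone methide tautomerises by loss of H3 to the conjugated chromene, the product has no further benzylic hydrogen, and the ring A phenol is held by its hydrogen bond to the ketone on the side away from C4.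

Compound list
1 | 4-hydroxy-6-methyl-2H-pyran-2-one | CC1=CC(O)=CC(=O)O1 | starting material
2 | 4-isopropoxy-6-methyl-2H-pyran-2-one | CC1=CC(OC(C)C)=CC(=O)O1 | intermediate
3 | 4-isopropoxy-2-oxo-2H-pyran-6-carbaldehyde | CC(C)OC1=CC(=O)OC(C=O)=C1 | intermediate
4 | 1,3,5-trimethoxybenzene | COc1cc(OC)cc(OC)c1 | starting material
5 | 2,4,6-trimethoxyphenyllithium | [Li]c1c(OC)cc(OC)cc1OC | intermediate
6 | 6-[hydroxy(2,4,6-trimethoxyphenyl)methyl]-4-isopropoxy-2H-pyran-2-one (racemic) | CC(C)OC1=CC(=O)OC(C(O)c2c(OC)cc(OC)cc2OC)=C1 | intermediate
7 | 4-isopropoxy-6-(2,4,6-trimethoxybenzoyl)-2H-pyran-2-one | CC(C)OC1=CC(=O)OC(C(=O)c2c(OC)cc(OC)cc2OC)=C1 | intermediate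
8 | glutaric anhydride | O=C1CCCC(=O)O1 | starting material
9 | 5-hydroxy-5-methylhexanoic acid | CC(C)(O)CCCC(=O)O | intermediate
10 | 6,6-dimethyltetrahydro-2H-pyran-2-one | CC1(C)CCCC(=O)O1 | intermediate
11 | lithium enolate of 10 | [Li]OC1=CCCC(C)(C)O1 | intermediate
12 | 6-(tert-butyldimethylsilyloxy)-2,2-dimethyl-3,4-dihydro-2H-pyran | CC1(C)CCC=C(O[Si](C)(C)C(C)(C)C)O1 | intermediate
13 | bridged 2-oxabicyclo[2.2.2]oct-5-en-3-one adduct, pyrone C6 bonded to C4a and pyrone C3 to C8a, tetrahydropyran cis-fused, OTBS on C8a (racemic, bridgehead configuration endo or exo left open) | O=C1OC2(C(=O)c3c(OC)cc(OC)cc3OC)C=C(OC(C)C)C1[C@@]1(O[Si](C)(C)C(C)(C)C)OC(C)(C)CC[C@@H]21 | intermediate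
14 | [8a-(tert-butyldimethylsilyloxy)-7-isopropoxy-2,2-dimethyl-3,4,4a,8a-tetrahydro-2H-chromen-5-yl](2,4,6-trimethoxyphenyl)methanone (racemic, H4a and OTBS cis) | CC(C)OC1=C[C@@]2(O[Si](C)(C)C(C)(C)C)OC(C)(C)CC[C@H]2C(C(=O)c2c(OC)cc(OC)cc2OC)=C1 | intermediate
15 | (7-isopropoxy-2,2-dimethylchroman-5-yl)(2,4,6-trimethoxyphenyl)methanone | CC(C)Oc1cc(C(=O)c2c(OC)cc(OC)cc2OC)c2c(c1)OC(C)(C)CC2 | intermediate
16 | bis(dichloroboryl) aryloxide of 17 | COc1cc(OB(Cl)Cl)c(C(=O)c2cc(OB(Cl)Cl)cc3c2CCC(C)(C)O3)c(OC)c1 | intermediate
17 | (7-hydroxy-2,2-dimethylchroman-5-yl)(2-hydroxy-4,6-dimethoxyphenyl)methanone | COc1cc(O)c(C(=O)c2cc(O)cc3c2CCC(C)(C)O3)c(OC)c1 | intermediate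
18 | para-quinone methide, 5-(2-hydroxy-4,6-dimethoxybenzoyl)-2,2-dimethyl-2,3-dihydro-7H-chromen-7-one | COc1cc(O)c(C(=O)C2=CC(=O)C=C3OC(C)(C)CC=C23)c(OC)c1 | intermediate
19 | (2-hydroxy-4,6-dimethoxyphenyl)(7-hydroxy-2,2-dimethyl-2H-chromen-5-yl)methanone | COc1cc(O)c(C(=O)c2cc(O)cc3c2C=CC(C)(C)O3)c(OC)c1 | target

Total step count: 9. Longest linear sequence: 7 steps (steps 1, 2, 3, 4, 7, 8 and 9, from 1).

Steps most likely to fail

Step 7. The cycloaddition may be too slow, because the C4 alkoxy donor raises the diene LUMO and C6 is crowded. Several side processes could then win: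
- thermal retro-ene decay of the ketene acetal at its tertiary C–O bond;
- silyl transfer after the first bond has formed;
- hetero-(4+2) capture through the aroyl enone;
- the reverse orientation of addition.

The fallback gives up the pyrone annulation and builds the chroman on a bought benzene ring. It sets out from 1,3,5-trimethoxybenzene 4, used as its lithio derivative 5, and comes back at 15.
- Purchased methyl 3,5-dihydroxybenzoate F1 is mono-alkylated with 2-bromopropane (K2CO3, DMF) to methyl 3-hydroxy-5-isopropoxybenzoate F2.
- The remaining phenol is etherified with 3-chloro-3-methylbut-1-yne (DBU, CuCl2 cat., MeCN) to methyl 3-isopropoxy-5-[(2-methylbut-3-yn-2-yl)oxy]benzoate F3.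
- Heating in N,N-diethylaniline starts the aromatic propargyl Claisen rearrangement, hydrogen shift and 6π closure. This should give methyl 7-isopropoxy-2,2-dimethyl-2H-chromene-5-carboxylate F4. The meta ester steers migration toward itself and the meta alkoxy group steers it away from itself, so both favour the carbon next to the ester.
- Hydrogenation (H2, Pd/C, EtOAc) gives methyl 7-isopropoxy-2,2-dimethylchroman-5-carboxylate F5.
- Acylation of 5 by F5 (THF, –78 °C to rt) should stop at ketone 15, because four ortho substituents block a second addition.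

Step 9. The free phenols may undergo oxidative coupling or form adducts with the quinone. The quinone methide may also be captured by a nucleophile before it loses H3. The fallback reverses the order of the last two operations, so that no phenol is present during the oxidation. It sets out from 15 and comes back at 19. DDQ in refluxing dioxane dehydrogenates the fully etherified chroman to (7-isopropoxy-2,2-dimethyl-2H-chromen-5-yl)(2,4,6-trimethoxyphenyl)methanone F6. BCl3 in CH2Cl2, held between –78 and 0 °C for the shortest time needed, then removes the isopropyl group and one ortho methyl group.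

Step 3. The aryllithium may attack the lactone carbonyl or C6 and open the pyrone, or it may simply deprotonate the substrate. The fallback replaces the carbanion by an electrophilic aromatic substitution. It sets out from 3 and comes back at 7, so step 4 is no longer needed. Pinnick oxidation (NaClO2, NaH2PO4, 2-methylbut-2-ene, t-BuOH/H2O) gives 4-isopropoxy-2-oxo-2H-pyran-6-carboxylic acid F7. Its mixed anhydride with trifluoroacetic anhydride (CH2Cl2, 0 °C to rt) then acylates 1,3,5-trimethoxybenzene 4 in a Friedel–Crafts reaction.

Further compounds
F1 | step 7 | methyl 3,5-dihydroxybenzoate (purchased) | COC(=O)c1cc(O)cc(O)c1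
F2 | step 7 | methyl 3-hydroxy-5-isopropoxybenzoate | COC(=O)c1cc(O)cc(OC(C)C)c1
F3 | step 7 | methyl 3-isopropoxy-5-[(2-methylbut-3-yn-2-yl)oxy]benzoate | COC(=O)c1cc(OC(C)C)cc(OC(C)(C)C#C)c1
F4 | step 7 | methyl 7-isopropoxy-2,2-dimethyl-2H-chromene-5-carboxylate | COC(=O)c1cc(OC(C)C)cc2c1C=CC(C)(C)O2
F5 | step 7 | methyl 7-isopropoxy-2,2-dimethylchroman-5-carboxylate | COC(=O)c1cc(OC(C)C)cc2c1CCC(C)(C)O2
F6 | step 9 | (7-isopropoxy-2,2-dimethyl-2H-chromen-5-yl)(2,4,6-trimethoxyphenyl)methanone | CC(C)Oc1cc(C(=O)c2c(OC)cc(OC)cc2OC)c2c(c1)OC(C)(C)C=C2
F7 | step 3 | 4-isopropoxy-2-oxo-2H-pyran-6-carboxylic acid | CC(C)OC1=CC(=O)OC(C(=O)O)=C1
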